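Assumption: the SMILES is read literally, that is furofuran (1S,3aR,4S,6aR) as in (+)-pinoresinol, (S) at the ketone α-carbon, and a 2,3-cis (2S,3S) dihydrobenzofuran; this stereoisomer is the one made.

## Retrosynthetic overview

1. Target 18 ⇐ bis-silyl ether 17 ⇐ mono-hydrazone 15 of the C2-symmetric bis(α-aryl-β-hydroxy ketone) 14. The dihydrobenzofuran is closed last by forming its C2–O1 bond (carbene O–H insertion); the untouched arm stays as the ketone.
2. 14 ⇐ bis-deoxybenzoin 11 by twofold catalytic asymmetric hydroxymethylation (sets both (S) arm centres) ⇐ dibromide 8 + ketone 10 by twofold Pd ketone α-arylation.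
3. Furofuran 8 ⇐ epoxy ether 6 by titanocene radical cyclisation (first tetrahydrofuran ring) and iodine-triggered C–O closure (second ring) ⇐ Williamson C–O union of epoxy alcohol 4 with cinnamyl bromide 5.
4. 4 and 5 both ⇐ allylic alcohol 3 ⇐ 5-bromovanillin 1; Sharpless kinetic resolution of 3 supplies the absolute configuration of the core.
5. Ring order: tetrahydrofuran ring 1, tetrahydrofuran ring 2, dihydrobenzofuran.

## Route

Step 1
Reactants: 1 5-bromovanillin (3-bromo-4-hydroxy-5-methoxybenzaldehyde)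
Product: 2 4-(benzyloxy)-3-bromo-5-methoxybenzaldehyde
Conditions: BnBr, K2CO3, DMF, 60 °C
Reagents that add atoms: benzyl bromide BrCc1ccccc1
Why: Williamson O-alkylation of the phenoxide; the benzyl ether survives the Grignard, titanium and palladium steps and is later removed by neutral hydrogenolysis.

Step 2
Reactants: 2 4-(benzyloxy)-3-bromo-5-methoxybenzaldehyde
Product: 3 rac-1-[4-(benzyloxy)-3-bromo-5-methoxyphenyl]prop-2-en-1-ol
Conditions: CH2=CHMgBr, THF, −20 → 0 °C; aq NH4Cl
Reagents that add atoms: vinylmagnesium bromide C=C[Mg]Br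
Why: Grignard 1,2-addition to the aldehyde (the aryl bromide does not exchange at this temperature); the carbinol centre is formed racemic and is resolved in step 3.

Step 3
Reactants: 3 rac-1-[4-(benzyloxy)-3-bromo-5-methoxyphenyl]prop-2-en-1-ol
Product: 4 (R)-[4-(benzyloxy)-3-bromo-5-methoxyphenyl][(S)-oxiran-2-yl]methanol (erythro)
Conditions: Ti(OiPr)4, D-(−)-diisopropyl tartrate, t-BuOOH (0.45 equiv), 4 Å MS, CH2Cl2, −20 °C
Reagents that add atoms: tert-butyl hydroperoxide CC(C)(C)OO
Why: Sharpless kinetic resolution (asymmetric epoxidation of a secondary allylic alcohol): the (S)-alcohol is epoxidised fast and erythro-selectively, which fixes the benzylic C–O centre that becomes a furofuran benzylic carbon (the L-(+) ester would give the antipodal series); the unreacted (R)-enriched 3 is recovered for step 4.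

Step 4
Reactants: 3 rac-1-[4-(benzyloxy)-3-bromo-5-methoxyphenyl]prop-2-en-1-ol (a second portion, or the (R)-enriched alcohol recovered from step 3)
Product: 5 (E)-2-(benzyloxy)-1-bromo-5-(3-bromoprop-1-en-1-yl)-3-methoxybenzene
Conditions: PBr3, Et2O, 0 °C; used at once
Reagents that add atoms: phosphorus tribromide BrP(Br)Br
Why: bromination with allylic transposition (SN2'/ion-pair return) gives the conjugated primary (E)-cinnamyl bromide; the carbinol centre is erased, so either enantiomer of 3 serves.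

Step 5
Reactants: 4 (R)-[4-(benzyloxy)-3-bromo-5-methoxyphenyl][(S)-oxiran-2-yl]methanol; 5 (E)-2-(benzyloxy)-1-bromo-5-(3-bromoprop-1-en-1-yl)-3-methoxybenzene
Product: 6 (S)-2-{(R)-[4-(benzyloxy)-3-bromo-5-methoxyphenyl]{[(E)-3-[4-(benzyloxy)-3-bromo-5-methoxyphenyl]prop-2-en-1-yl]oxy}methyl}oxirane
Conditions: NaH, Bu4NI (cat.), THF, 0 → 23 °C
Reagents that add atoms: none
Why: Williamson etherification of the secondary alkoxide with the reactive allylic bromide, run cold and aprotic to outrun Payne rearrangement; this is the first C–O bond of the furofuran and no stereocentre is touched.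

Step 6
Reactants: 6 epoxy cinnamyl ether
Product: 8 (1S,3aR,4S,6aR)-1,4-bis[4-(benzyloxy)-3-bromo-5-methoxyphenyl]tetrahydro-1H,3H-furo[3,4-c]furan, via iodo alcohol 7 (not isolated)
Conditions: Cp2TiCl2, Zn, THF, 23 °C; then I2, 60 °C
Reagents that add atoms: none
Why: Nugent–RajanBabu reductive epoxide opening by trivalent titanium (Cp2TiCl) gives a secondary radical that closes 5-exo-trig onto the cinnamyl alkene (2,3-trans, 3,4-cis under control of the existing benzylic centre), and iodination of the benzylic terminus lets the titanium alkoxide close the second ring by C–O bond formation with the aryl group exo, giving the pinoresinol-type bicycle.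

Step 7
Reactants: 9 acetovanillone (1-(4-hydroxy-3-methoxyphenyl)ethan-1-one)
Product: 10 1-{3-methoxy-4-[(triisopropylsilyl)oxy]phenyl}ethan-1-one
Conditions: i-Pr3SiCl, imidazole, DMF, 23 °C
Reagents that add atoms: triisopropylsilyl chloride CC(C)[Si](Cl)(C(C)C)C(C)C
Why: phenol silylation; the bulky aryl silyl ether tolerates the phosphate base, Lewis acid, hydrogenation and hydrazine used later and is cleaved by fluoride at the end.

Step 8
Reactants: 8 dibenzyl dibromo furofuran; 10 silylated acetovanillone (3 equiv per bromide)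
Product: 11 bis-deoxybenzoin: 8 in which each bromine is replaced by CH2C(=O)Ar, Ar = 3-methoxy-4-[(triisopropylsilyl)oxy]phenyl
Conditions: Pd2(dba)3 (2.5 mol %), Xantphos (6 mol %), K3PO4, toluene, 90 °C
Reagents that add atoms: none
Why: palladium-catalysed ketone α-arylation (Buchwald–Hartwig type, zerovalent/divalent palladium cycle); the wide-bite-angle ligand, mild phosphate base and excess methyl ketone favour mono-arylation at each bromide, and no stereocentre is formed.

Step 9
Reactants: 11 bis-deoxybenzoin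
Product: 12 bis[(Z)-trimethylsilyl enol ether] of 11
Conditions: Me3SiOTf, Et3N, CH2Cl2, 0 °C
Reagents that add atoms: trimethylsilyl triflate C[Si](C)(C)OS(=O)(=O)C(F)(F)F
Why: soft enolisation and O-silylation of the acidic benzylic ketone gives the conjugated (Z)-enol silanes (aryl groups trans) needed for a face-selective aldol.

Step 10
Reactants: 12 bis(silyl enol ether)
Product: 13 C2-symmetric bis(β-hydroxy ketone): each arm is ArC(=O)–CH(CH2OH)– on the central ring, both new centres (S), central phenols still benzylated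
Conditions: Sc(OTf)3 (20 mol %), (S,S)-6,6'-bis(1-hydroxy-2,2-dimethylpropyl)-2,2'-bipyridine (24 mol %), aq HCHO, DME/H2O 9:1, −20 °C
Reagents that add atoms: formaldehyde C=O
Why: catalytic asymmetric Mukaiyama aldol (hydroxymethylation) in water: the chiral scandium–bipyridine complex selects the enolate face at each arm independently, and the weakly acidic medium avoids enolisation or retro-aldol of the product; the sense of induction is assigned by analogy with propiophenone enolates and the ligand antipode is used if this aryl-substituted enolate reacts in the opposite sense.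

Step 11
Reactants: 13 dibenzyl bis(β-hydroxy ketone)
Product: 14 C2-symmetric diphenol bis(β-hydroxy ketone)
Conditions: H2 (1 atm), 5% Pd/C, EtOAc, 23 °C
Reagents that add atoms: none
Why: hydrogenolysis of the two aryl benzyl ethers under neutral conditions, which neither enolise the α-aryl ketones nor dehydrate the o-hydroxyaryl ketones to benzofurans.

Step 12
Reactants: 14 diphenol bis(β-hydroxy ketone)
Product: 15 mono-hydrazone of 14 (one C=O replaced by C=N–NH2, configuration unchanged)
Conditions: N2H4·H2O (3 equiv), EtOH, 23 °C, stopped near half conversion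
Reagents that add atoms: hydrazine (as monohydrate) NN
Why: hydrazone condensation; the two ketones are equivalent by C2 symmetry, so the mono-hydrazone forms statistically (about 45% per pass, 14 recovered and recycled), and the weak base at room temperature is chosen to leave the α-centres intact.

Step 13
Reactants: 15 mono-hydrazone
Product: 17 O,O'-bis(triisopropylsilyl) ether of the target with the (2S,3S)-cis-dihydrobenzofuran closed, via diazo compound 16 (not isolated)
Conditions: MnO2, CH2Cl2, −20 °C, 20 min; cold filtration; Rh2(O2CCPh3)4 (2 mol %), CH2Cl2, −78 → −20 °C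
Reagents that add atoms: none
Why: Proposed new method: intramolecular phenol O–H insertion of a donor/donor (aryl/alkyl) carbene, made by MnO2 dehydrogenation of the free hydrazone to diazo compound 16 and loss of N2 at a bulky divalent rhodium carboxylate; the phenol oxygen attacks the electrophilic carbene carbon to close the five-membered ring (the primary OH could only give an oxetane), the dirhodium unit of the rhodium-bound oxonium ylide lies anti to the C3 CH2OH group and the 1,2-proton shift replaces rhodium on that face, so H-2 ends trans to CH2OH and the aryl group cis (2S,3S), with no benzylic cation or quinone methide that would leak to the trans isomer and with the bulky carboxylate at low temperature suppressing the 1,2-hydride shift to a stilbene; the closest known reaction types are C–H insertion of hydrazone-derived donor/donor rhodium carbenes (which gives cis-2-aryl-2,3-dihydrobenzofurans) and catalytic O–H insertion of diazo compounds into phenols.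

Step 14
Reactants: 17 bis(triisopropylsilyl) ether of the target
Product: 18 target CNP0174045.1
Conditions: Bu4NF/AcOH (1:1), THF, 0 °C
Reagents that add atoms: none
Why: fluoride cleavage of the two aryl silyl ethers, buffered so that no free phenoxide can epimerise the ketone α-centre or open the cis-dihydrobenzofuran by retro-oxa-Michael reaction.

## Compound list

1 | 5-bromovanillin | COc1cc(C=O)cc(Br)c1O | starting material
2 | 4-(benzyloxy)-3-bromo-5-methoxybenzaldehyde | COc1cc(C=O)cc(Br)c1OCc1ccccc1 | intermediate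
3 | rac-1-[4-(benzyloxy)-3-bromo-5-methoxyphenyl]prop-2-en-1-ol | COc1cc(C(O)C=C)cc(Br)c1OCc1ccccc1 | intermediate
4 | (R)-[4-(benzyloxy)-3-bromo-5-methoxyphenyl][(S)-oxiran-2-yl]methanol | O[C@H](c1cc(Br)c(OCc2ccccc2)c(OC)c1)[C@@H]1CO1 | intermediate
5 | (E)-2-(benzyloxy)-1-bromo-5-(3-bromoprop-1-en-1-yl)-3-methoxybenzene | COc1cc(/C=C/CBr)cc(Br)c1OCc1ccccc1 | intermediate
6 | (S)-2-{(R)-aryl[(E)-3-arylprop-2-en-1-yloxy]methyl}oxirane, aryl = 4-(benzyloxy)-3-bromo-5-methoxyphenyl | COc1cc(/C=C/CO[C@H](c2cc(Br)c(OCc3ccccc3)c(OC)c2)[C@@H]2CO2)cc(Br)c1OCc1ccccc1 | intermediate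
7 | [(2S,3R,4R)-2-aryl-4-[aryl(iodo)methyl]oxolan-3-yl]methanol, aryl as in 6, iodide epimers, present as its titanium alkoxide, drawn as the alcohol | COc1cc(cc(Br)c1OCc1ccccc1)[C@H]1OC[C@H](C(I)c2cc(Br)c(OCc3ccccc3)c(OC)c2)[C@@H]1CO | intermediate
8 | (1S,3aR,4S,6aR)-1,4-bis[4-(benzyloxy)-3-bromo-5-methoxyphenyl]tetrahydro-1H,3H-furo[3,4-c]furan | COc1cc(cc(Br)c1OCc1ccccc1)[C@H]1OC[C@H]2[C@@H]1CO[C@@H]2c1cc(Br)c(OCc2ccccc2)c(OC)c1 | intermediate
9 | acetovanillone | CC(=O)c1ccc(O)c(OC)c1 | starting material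
10 | 1-{3-methoxy-4-[(triisopropylsilyl)oxy]phenyl}ethan-1-one | CC(=O)c1ccc(O[Si](C(C)C)(C(C)C)C(C)C)c(OC)c1 | intermediate
11 | bis-deoxybenzoin (each bromine of 8 replaced by CH2C(=O)Ar) | COc1cc(C(=O)Cc2cc([C@H]3OC[C@H]4[C@@H]3CO[C@@H]4c3cc(OC)c(OCc4ccccc4)c(c3)CC(=O)c3ccc(O[Si](C(C)C)(C(C)C)C(C)C)c(OC)c3)cc(OC)c2OCc2ccccc2)ccc1O[Si](C(C)C)(C(C)C)C(C)C | intermediate
12 | bis[(Z)-trimethylsilyl enol ether] of 11 | COc1cc(/C(O[Si](C)(C)C)=C/c2cc([C@H]3OC[C@H]4[C@@H]3CO[C@@H]4c3cc(OC)c(OCc4ccccc4)c(c3)/C=C(\O[Si](C)(C)C)c3ccc(O[Si](C(C)C)(C(C)C)C(C)C)c(OC)c3)cc(OC)c2OCc2ccccc2)ccc1O[Si](C(C)C)(C(C)C)C(C)C | intermediate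
13 | dibenzyl bis[(S)-α-(hydroxymethyl)] ketone | COc1cc(C(=O)[C@H](CO)c2cc([C@H]3OC[C@H]4[C@@H]3CO[C@@H]4c3cc(OC)c(OCc4ccccc4)c(c3)[C@@H](CO)C(=O)c3ccc(O[Si](C(C)C)(C(C)C)C(C)C)c(OC)c3)cc(OC)c2OCc2ccccc2)ccc1O[Si](C(C)C)(C(C)C)C(C)C | intermediate
14 | diphenol bis[(S)-α-(hydroxymethyl)] ketone | COc1cc(C(=O)[C@H](CO)c2cc([C@H]3OC[C@H]4[C@@H]3CO[C@@H]4c3cc(OC)c(O)c(c3)[C@@H](CO)C(=O)c3ccc(O[Si](C(C)C)(C(C)C)C(C)C)c(OC)c3)cc(OC)c2O)ccc1O[Si](C(C)C)(C(C)C)C(C)C | intermediate
15 | mono-hydrazone of 14 | COc1cc(C(=O)[C@H](CO)c2cc([C@H]3OC[C@H]4[C@@H]3CO[C@@H]4c3cc(OC)c(O)c(c3)[C@@H](CO)C(=NN)c3ccc(O[Si](C(C)C)(C(C)C)C(C)C)c(OC)c3)cc(OC)c2O)ccc1O[Si](C(C)C)(C(C)C)C(C)C | intermediate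
16 | aryl alkyl diazo compound from 15 | COc1cc(C(=O)[C@H](CO)c2cc([C@H]3OC[C@H]4[C@@H]3CO[C@@H]4c3cc(OC)c(O)c(c3)[C@@H](CO)C(=[N+]=[N-])c3ccc(O[Si](C(C)C)(C(C)C)C(C)C)c(OC)c3)cc(OC)c2O)ccc1O[Si](C(C)C)(C(C)C)C(C)C | intermediate
17 | O,O'-bis(triisopropylsilyl) ether of the target | COc1cc(C(=O)[C@H](CO)c2cc([C@H]3OC[C@H]4[C@@H]3CO[C@@H]4c3cc(OC)c4c(c3)[C@@H](CO)[C@@H](c3ccc(O[Si](C(C)C)(C(C)C)C(C)C)c(OC)c3)O4)cc(OC)c2O)ccc1O[Si](C(C)C)(C(C)C)C(C)C | intermediate
18 | CNP0174045.1 | COc1cc(C(=O)[C@H](CO)c2cc([C@H]3OC[C@H]4[C@@H]3CO[C@@H]4c3cc(OC)c4c(c3)[C@@H](CO)[C@@H](c3ccc(O)c(OC)c3)O4)cc(OC)c2O)ccc1O | target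

## Step count and risks

Total step count: 14. Longest linear sequence: 12 (steps 1, 2, 3, 5, 6, 8, 9, 10, 11, 12, 13, 14).

**Step 13 (the proposed O–H insertion, with its feeder step 12).** The risks are: epimerisation of the α-centre while the hindered hydrazone forms; MnO2 attacking the free phenols; uncatalysed protonation of the diazo compound by the neighbouring phenol, which would give the trans ring through an ion pair; proton relay by the free primary OH; and 1,2-hydride shift. The fallback uses known chemistry; it sets out from compound 13 and comes back to the route at compound 18. The two primary alcohols of 13 are silylated (t-BuMe2SiCl, imidazole) to give the bis(tert-butyldimethylsilyl) ether F8. One of the two equivalent ketones is reduced under catalyst control with 2-methyl-CBS-oxazaborolidine (the enantiomer that delivers the drawn carbinol centre) and BH3·SMe2 (half an equivalent of hydride, unreacted F8 recycled) to the (1R)-benzylic alcohol F9. Hydrogenolysis (H2, Pd/C) frees the central phenols and gives the diphenol alcohol F10. A Mitsunobu reaction (PPh3, DIAD, toluene, 0 °C) lets the neighbouring phenol displace the activated benzylic oxygen with inversion, the primary oxygen being blocked, and gives the cis-dihydrobenzofuran tetrasilyl ether F11. Bu4NF/AcOH then removes all four silyl groups and gives 18.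

**Step 10 (twofold asymmetric hydroxymethylation).** The risks are two catalyst-controlled events on a large, poorly soluble diaryl enol silane, competing protodesilylation, and the unverified sense of induction. The fallback sets out from compound 11 and comes back at compound 14. Compound 11 is condensed with (S)-1-amino-2-(methoxymethyl)pyrrolidine to the bis-SAMP hydrazone F5. The aza-enolates (LiN(iPr)2, THF, −78 °C) are alkylated with benzyl chloromethyl ether at −100 °C to give the bis[α-(benzyloxymethyl)] hydrazone F6 (Enders alkylation, auxiliary control; the RAMP antipode is taken if the opposite sense is needed). Aqueous oxalic acid cleaves the auxiliary without epimerisation to the bis[α-(benzyloxymethyl)] ketone F7. Hydrogenolysis under the conditions of step 11 removes all four benzyl groups and gives 14.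

**Step 6 (titanocene radical cyclisation and iodine-triggered ring closure).** The risks are Payne-isomerised material from step 5, diastereomer leakage in the 5-exo closure, and acid-driven epimerisation at 60 °C. The fallback sets out from compound 1 and comes back at compound 8. Wittig olefination of 1 with Ph3P=CHCO2Et gives ethyl (E)-5-bromoferulate F1. Reduction with i-Bu2AlH gives (E)-5-bromoconiferyl alcohol F2. Biomimetic oxidative β–β dimerisation (FeCl3, aqueous acetone), in which the bromine blocks 5-coupling, gives crystalline racemic 5,5'-dibromopinoresinol F3. Preparative chiral SFC delivers the (1S,3aR,4S,6aR) enantiomer F4. Benzylation (BnBr, K2CO3) gives 8.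

## Further compounds

F1 | step 6 | ethyl (E)-3-(3-bromo-4-hydroxy-5-methoxyphenyl)acrylate | CCOC(=O)/C=C/c1cc(Br)c(O)c(OC)c1
F2 | step 6 | (E)-5-bromoconiferyl alcohol | OC/C=C/c1cc(Br)c(O)c(OC)c1
F3 | step 6 | rac-5,5'-dibromopinoresinol (relative configuration as in pinoresinol) | COc1cc(cc(Br)c1O)C1OCC2C1COC2c1cc(Br)c(O)c(OC)c1
F4 | step 6 | (1S,3aR,4S,6aR)-5,5'-dibromopinoresinol | COc1cc(cc(Br)c1O)[C@H]1OC[C@H]2[C@@H]1CO[C@@H]2c1cc(Br)c(O)c(OC)c1
F5 | step 10 | bis-SAMP hydrazone of 11 | COc1cc(C(=NN2CCC[C@H]2COC)Cc2cc([C@H]3OC[C@H]4[C@@H]3CO[C@@H]4c3cc(OC)c(OCc4ccccc4)c(c3)CC(=NN3CCC[C@H]3COC)c3ccc(O[Si](C(C)C)(C(C)C)C(C)C)c(OC)c3)cc(OC)c2OCc2ccccc2)ccc1O[Si](C(C)C)(C(C)C)C(C)C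
F6 | step 10 | bis[α-(benzyloxymethyl)] bis-SAMP hydrazone | COc1cc(C(=NN2CCC[C@H]2COC)[C@H](COCc2ccccc2)c2cc([C@H]3OC[C@H]4[C@@H]3CO[C@@H]4c3cc(OC)c(OCc4ccccc4)c(c3)[C@@H](COCc3ccccc3)C(=NN3CCC[C@H]3COC)c3ccc(O[Si](C(C)C)(C(C)C)C(C)C)c(OC)c3)cc(OC)c2OCc2ccccc2)ccc1O[Si](C(C)C)(C(C)C)C(C)C
F7 | step 10 | bis[α-(benzyloxymethyl)] ketone (13 with both primary OH benzylated) | COc1cc(C(=O)[C@H](COCc2ccccc2)c2cc([C@H]3OC[C@H]4[C@@H]3CO[C@@H]4c3cc(OC)c(OCc4ccccc4)c(c3)[C@@H](COCc3ccccc3)C(=O)c3ccc(O[Si](C(C)C)(C(C)C)C(C)C)c(OC)c3)cc(OC)c2OCc2ccccc2)ccc1O[Si](C(C)C)(C(C)C)C(C)C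
F8 | step 13 | bis(tert-butyldimethylsilyl) ether of 13 | COc1cc(C(=O)[C@H](CO[Si](C)(C)C(C)(C)C)c2cc([C@H]3OC[C@H]4[C@@H]3CO[C@@H]4c3cc(OC)c(OCc4ccccc4)c(c3)[C@@H](CO[Si](C)(C)C(C)(C)C)C(=O)c3ccc(O[Si](C(C)C)(C(C)C)C(C)C)c(OC)c3)cc(OC)c2OCc2ccccc2)ccc1O[Si](C(C)C)(C(C)C)C(C)C
F9 | step 13 | mono-(1R)-benzylic alcohol from F8 | COc1cc(C(=O)[C@H](CO[Si](C)(C)C(C)(C)C)c2cc([C@H]3OC[C@H]4[C@@H]3CO[C@@H]4c3cc(OC)c(OCc4ccccc4)c(c3)[C@@H](CO[Si](C)(C)C(C)(C)C)[C@@H](O)c3ccc(O[Si](C(C)C)(C(C)C)C(C)C)c(OC)c3)cc(OC)c2OCc2ccccc2)ccc1O[Si](C(C)C)(C(C)C)C(C)C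
F10 | step 13 | diphenol (1R)-alcohol | COc1cc(C(=O)[C@H](CO[Si](C)(C)C(C)(C)C)c2cc([C@H]3OC[C@H]4[C@@H]3CO[C@@H]4c3cc(OC)c(O)c(c3)[C@@H](CO[Si](C)(C)C(C)(C)C)[C@@H](O)c3ccc(O[Si](C(C)C)(C(C)C)C(C)C)c(OC)c3)cc(OC)c2O)ccc1O[Si](C(C)C)(C(C)C)C(C)C
F11 | step 13 | cis-dihydrobenzofuran tetrasilyl ether | COc1cc(C(=O)[C@H](CO[Si](C)(C)C(C)(C)C)c2cc([C@H]3OC[C@H]4[C@@H]3CO[C@@H]4c3cc(OC)c4c(c3)[C@@H](CO[Si](C)(C)C(C)(C)C)[C@@H](c3ccc(O[Si](C(C)C)(C(C)C)C(C)C)c(OC)c3)O4)cc(OC)c2O)ccc1O[Si](C(C)C)(C(C)C)C(C)C
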